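**Plan**

1. Numbering: chroman O1, C2, C3, C4, C4a to C8a (benzo ring = ring A, dihydropyran = ring C); the resorcinol ring is ring B. The retrosynthesis first removes the three phenol ethers and the two methyl groups of the tertiary alcohol (ester + MeMgBr), then cuts C4–C4a and O1–C8a together, the two bonds that tie the C2–C3–C4 chain to ring A.
2. Enabling feature: on ring A the oxygen-bearing carbon C8a lies between C8 (which carries the side chain) and C4a. An aryl iodide at C8a with the C8 chain as its only ortho substituent and a free C4a–H is the substrate pattern of a Catellani reaction, so one Pd(OAc)2/norbornene event can alkylate C4a and etherify C8a with a 1,3-bromohydrin that already holds C3 and ring B.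
3. Forward, ring B fragment: resorcinol, prenyl ether, aromatic Claisen rearrangement (gives the 1,1-dimethylallyl group), iodide, 3-aryloxetane, enantioselective opening to the (R)-bromohydrin.
4. Forward, ring A fragment: 2-fluoro-6-iodobenzaldehyde, silylethyl ether by SNAr, Wittig, diimide. The annulation then joins the fragments and closes ring C; MeMgBr and fluoride finish.
5. Stereochemistry: the only stereocenter, C3, is set by catalyst control in the desymmetrising oxetane opening and carried through the annulation, where no bond to C3 is made or broken.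

Key step: step 11

Remark: in step 7 the antipode of the squaramide catalyst is taken to be the one that delivers bromide to the pro-R ring CH2 of the oxetane; both antipodes are accessible and the sense would be confirmed by correlation on the first run.

**Route**

Step 1
Reactants: 1 resorcinol; 2 prenyl bromide (1-bromo-3-methylbut-2-ene)
Product: 3 3-[(3-methylbut-2-en-1-yl)oxy]phenol
Conditions: K2CO3 (1.1 equiv), 1 in excess (3 equiv), acetone, reflux
Reagents that add atoms: none
Why: Williamson ether synthesis, in which the excess of the cheap diphenol holds the alkylation at the mono-ether and carbonate in acetone favours O- over C-prenylation.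

Step 2
Reactants: 3 3-[(3-methylbut-2-en-1-yl)oxy]phenol
Product: 4 trimethyl(2-{3-[(3-methylbut-2-en-1-yl)oxy]phenoxy}ethyl)silane
Conditions: Me3SiCH2CH2OH, PPh3, DIAD, THF, 0 °C to rt
Reagents that add atoms: 2-(trimethylsilyl)ethanol, C[Si](C)(C)CCO
Why: Mitsunobu etherification of the phenol with a primary alcohol, which installs a 2-(trimethylsilyl)ethyl ether that is inert to heat, base, organometallics and low-temperature Lewis acids and is removed by fluoride at the end.

Step 3
Reactants: 4 trimethyl(2-{3-[(3-methylbut-2-en-1-yl)oxy]phenoxy}ethyl)silane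
Product: 6 2-(2-methylbut-3-en-2-yl)-5-[2-(trimethylsilyl)ethoxy]phenol, via dienone 5 (not isolated)
Conditions: N,N-diethylaniline, 185 °C, sealed tube, argon
Reagents that add atoms: none
Why: aromatic Claisen rearrangement ([3,3] shift, then tautomerisation of the dienone) should deliver the inverted 1,1-dimethylallyl group to the ortho carbon para to the silylethoxy group, because the ortho carbon between the two oxygens is too crowded for the forming quaternary centre, while the basic solvent suppresses acid-promoted follow-up reactions.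

Step 4
Reactants: 6 2-(2-methylbut-3-en-2-yl)-5-[2-(trimethylsilyl)ethoxy]phenol
Product: 7 1-(2-methylbut-3-en-2-yl)-2,4-bis[2-(trimethylsilyl)ethoxy]benzene
Conditions: Me3SiCH2CH2OH, PPh3, DIAD, THF (concentrated), rt to 40 °C
Reagents that add atoms: 2-(trimethylsilyl)ethanol, C[Si](C)(C)CCO
Why: Mitsunobu etherification, for which the phenol is acidic enough and the primary alcohol unhindered, so the ortho tert-alkyl group should only slow the reaction.

Step 5
Reactants: 7 1-(2-methylbut-3-en-2-yl)-2,4-bis[2-(trimethylsilyl)ethoxy]benzene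
Product: 8 1-iodo-5-(2-methylbut-3-en-2-yl)-2,4-bis[2-(trimethylsilyl)ethoxy]benzene
Conditions: NIS, MeCN, 0 °C to rt, dark
Reagents that add atoms: N-iodosuccinimide, O=C1CCC(=O)N1I
Why: electrophilic aromatic iodination should take place at the one unhindered ring carbon that is ortho to one ether oxygen and para to the other, far faster than at the monosubstituted alkene.

Step 6
Reactants: 8 1-iodo-5-(2-methylbut-3-en-2-yl)-2,4-bis[2-(trimethylsilyl)ethoxy]benzene; 9 3-iodooxetane
Product: 10 3-{5-(2-methylbut-3-en-2-yl)-2,4-bis[2-(trimethylsilyl)ethoxy]phenyl}oxetane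
Conditions: NiI2 (10 mol %), 4,4'-di-tert-butyl-2,2'-bipyridine (10 mol %), Zn dust (2 equiv), pyridine (cat.), DMA, 60 °C
Reagents that add atoms: none
Why: nickel-catalysed reductive cross-electrophile coupling of an aryl iodide with a secondary alkyl iodide, in which the aryl iodide adds to zerovalent nickel and the oxetan-3-yl radical is captured by the arylnickel species, while ethers, the alkene and the silanes are inert.

Step 7
Reactants: 10 3-{5-(2-methylbut-3-en-2-yl)-2,4-bis[2-(trimethylsilyl)ethoxy]phenyl}oxetane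
Product: 12 (2R)-3-bromo-2-{5-(2-methylbut-3-en-2-yl)-2,4-bis[2-(trimethylsilyl)ethoxy]phenyl}propan-1-ol, via silyl ether 11 (not isolated)
Conditions: Me3SiBr (1.5 equiv), chiral arylpyrrolidine-amide squaramide hydrogen-bond donor (5 mol %), t-BuOMe, −78 °C; then MeOH, citric acid, 0 °C
Reagents that add atoms: bromotrimethylsilane, C[Si](C)(C)Br
Why: enantioselective desymmetrising ring opening of a 3-aryloxetane with bromotrimethylsilane under chiral hydrogen-bond-donor catalysis, in which the squaramide-bound bromide attacks one of the two enantiotopic ring CH2 groups (the pro-R one) of the O-silylated oxetane and so sets the later C3 as R, after which methanolysis frees the primary alcohol.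

Step 8
Reactants: 13 2-fluoro-6-iodobenzaldehyde
Product: 14 2-iodo-6-[2-(trimethylsilyl)ethoxy]benzaldehyde
Conditions: Me3SiCH2CH2OH, NaH, THF, 0 °C; then 13, 0 °C to rt
Reagents that add atoms: 2-(trimethylsilyl)ethanol, C[Si](C)(C)CCO
Why: nucleophilic aromatic substitution (addition–elimination) of the fluoride ortho to the aldehyde by the sodium alkoxide, which leaves the iodide in place and brings in the phenol oxygen already protected.

Step 9
Reactants: 14 2-iodo-6-[2-(trimethylsilyl)ethoxy]benzaldehyde
Product: 15 methyl (2E)-3-{2-iodo-6-[2-(trimethylsilyl)ethoxy]phenyl}prop-2-enoate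
Conditions: Ph3P=CHCO2Me, toluene, 90 °C
Reagents that add atoms: methyl (triphenylphosphoranylidene)acetate, COC(=O)C=P(c1ccccc1)(c1ccccc1)c1ccccc1
Why: Wittig olefination with a stabilised ylide, which is E-selective and tolerates the aryl iodide.

Step 10
Reactants: 15 methyl (2E)-3-{2-iodo-6-[2-(trimethylsilyl)ethoxy]phenyl}prop-2-enoate
Product: 16 methyl 3-{2-iodo-6-[2-(trimethylsilyl)ethoxy]phenyl}propanoate
Conditions: TsNHNH2 (excess), NaOAc, THF–H2O, reflux
Reagents that add atoms: none
Why: diimide reduction, whose concerted syn transfer of H2 saturates the C=C bond without a metal hydride, so the C–I bond should stay untouched.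

Step 11
Reactants: 16 methyl 3-{2-iodo-6-[2-(trimethylsilyl)ethoxy]phenyl}propanoate; 12 (2R)-3-bromo-2-{5-(2-methylbut-3-en-2-yl)-2,4-bis[2-(trimethylsilyl)ethoxy]phenyl}propan-1-ol
Product: 17 methyl 3-[(3R)-3-{5-(2-methylbut-3-en-2-yl)-2,4-bis[2-(trimethylsilyl)ethoxy]phenyl}-7-[2-(trimethylsilyl)ethoxy]-3,4-dihydro-2H-chromen-8-yl]propanoate
Conditions: Pd(OAc)2 (10 mol %), 2-dicyclohexylphosphino-2',6'-diisopropoxybiphenyl (20 mol %), norbornene (1.5 equiv), Cs2CO3 (3 equiv), 16 (1.3 equiv), toluene, 100 °C
Reagents that add atoms: none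
Why: Proposed new method: oxidative addition of the C–I bond of 16 to zerovalent palladium, carbopalladation of norbornene and palladation of the one free ortho C–H give an aryl–norbornyl palladacycle, whose SN2-type oxidative addition to the primary C–Br bond of 12 (tetravalent palladium) and reductive elimination forge the aryl–CH2 bond; norbornene is then expelled by β-carbon elimination because both ortho positions are now filled, and the cesium alkoxide of the new side chain is O-arylated at the ipso carbon by C–O reductive elimination from divalent palladium. The closest known reaction types are the Catellani annulations of aryl iodides with epoxides (to 2,3-dihydrobenzofurans) and with bromoalkylamines (to indolines and tetrahydroquinolines), together with the palladium-catalysed intramolecular aryl etherification of primary alcohols; the use of a 1,3-bromohydrin to close a dihydropyran is the new element. Ring C closes in the second bond-forming event by C(sp2)–O reductive elimination from a seven-membered aryl(alkoxo)palladium chelate, that is, an intramolecular aryl etherification that gives the six-membered ring. No stereocenter is formed: C3 comes from 12 and should be retained, since no bond to it is made or broken and the SN2 event takes place at the neighbouring primary carbon. The step needs C-alkylation at the ortho carbon before O-arylation at the ipso carbon and no second ortho alkylation, and the propanoate chain on the other ortho carbon secures both, because it blocks that position and norbornene extrusion sets in only once both ortho positions are substituted. The ester rather than the free tertiary alcohol is carried so that no second alkoxide can compete for the ipso carbon.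

Step 12
Reactants: 17 methyl 3-[(3R)-3-{5-(2-methylbut-3-en-2-yl)-2,4-bis[2-(trimethylsilyl)ethoxy]phenyl}-7-[2-(trimethylsilyl)ethoxy]-3,4-dihydro-2H-chromen-8-yl]propanoate
Product: 19 4-[(3R)-3-{5-(2-methylbut-3-en-2-yl)-2,4-bis[2-(trimethylsilyl)ethoxy]phenyl}-7-[2-(trimethylsilyl)ethoxy]-3,4-dihydro-2H-chromen-8-yl]-2-methylbutan-2-ol, via methyl ketone 18 (not isolated)
Conditions: MeMgBr (4 equiv), THF, 0 °C to rt; then aqueous work-up
Reagents that add atoms: methylmagnesium bromide, C[Mg]Br
Why: double Grignard addition to the ester through the more reactive methyl ketone should give the tertiary alcohol, since nothing else in 17 is electrophilic.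

Step 13
Reactants: 19 4-[(3R)-3-{5-(2-methylbut-3-en-2-yl)-2,4-bis[2-(trimethylsilyl)ethoxy]phenyl}-7-[2-(trimethylsilyl)ethoxy]-3,4-dihydro-2H-chromen-8-yl]-2-methylbutan-2-ol
Product: 20 4-[(3R)-7-hydroxy-8-(3-hydroxy-3-methylbutyl)-3,4-dihydro-2H-chromen-3-yl]-6-(2-methylbut-3-en-2-yl)benzene-1,3-diol (target)
Conditions: Bu4NF (12 equiv), DMF, 80 °C, argon; then aq. NH4Cl
Reagents that add atoms: none
Why: fluoride attack on silicon with β-elimination of ethene and phenoxide should cleave all three aryl 2-(trimethylsilyl)ethyl ethers under non-acidic conditions, which matters because acid would cyclise the tertiary alcohol onto the C7 phenol or a ring B phenol onto the 1,1-dimethylallyl group.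

**Compound list**

1 | resorcinol (benzene-1,3-diol) | Oc1cccc(O)c1 | starting material
2 | prenyl bromide (1-bromo-3-methylbut-2-ene) | CC(C)=CCBr | starting material
3 | 3-[(3-methylbut-2-en-1-yl)oxy]phenol | CC(C)=CCOc1cccc(O)c1 | intermediate
4 | trimethyl(2-{3-[(3-methylbut-2-en-1-yl)oxy]phenoxy}ethyl)silane | CC(C)=CCOc1cccc(OCC[Si](C)(C)C)c1 | intermediate
5 | 6-(2-methylbut-3-en-2-yl)-3-[2-(trimethylsilyl)ethoxy]cyclohexa-2,4-dien-1-one (racemic, transient) | O=C1C=C(OCC[Si](C)(C)C)C=CC1C(C)(C)C=C | intermediate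
6 | 2-(2-methylbut-3-en-2-yl)-5-[2-(trimethylsilyl)ethoxy]phenol | C=CC(C)(C)c1ccc(OCC[Si](C)(C)C)cc1O | intermediate
7 | 1-(2-methylbut-3-en-2-yl)-2,4-bis[2-(trimethylsilyl)ethoxy]benzene | C=CC(C)(C)c1ccc(OCC[Si](C)(C)C)cc1OCC[Si](C)(C)C | intermediate
8 | 1-iodo-5-(2-methylbut-3-en-2-yl)-2,4-bis[2-(trimethylsilyl)ethoxy]benzene | C=CC(C)(C)c1cc(I)c(OCC[Si](C)(C)C)cc1OCC[Si](C)(C)C | intermediate
9 | 3-iodooxetane | IC1COC1 | starting material
10 | 3-{5-(2-methylbut-3-en-2-yl)-2,4-bis[2-(trimethylsilyl)ethoxy]phenyl}oxetane | C=CC(C)(C)c1cc(C2COC2)c(OCC[Si](C)(C)C)cc1OCC[Si](C)(C)C | intermediate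
11 | [(2R)-3-bromo-2-{5-(2-methylbut-3-en-2-yl)-2,4-bis[2-(trimethylsilyl)ethoxy]phenyl}propoxy]trimethylsilane | C=CC(C)(C)c1cc([C@@H](CBr)CO[Si](C)(C)C)c(OCC[Si](C)(C)C)cc1OCC[Si](C)(C)C | intermediate
12 | (2R)-3-bromo-2-{5-(2-methylbut-3-en-2-yl)-2,4-bis[2-(trimethylsilyl)ethoxy]phenyl}propan-1-ol | C=CC(C)(C)c1cc([C@@H](CBr)CO)c(OCC[Si](C)(C)C)cc1OCC[Si](C)(C)C | intermediate
13 | 2-fluoro-6-iodobenzaldehyde | O=Cc1c(F)cccc1I | starting material
14 | 2-iodo-6-[2-(trimethylsilyl)ethoxy]benzaldehyde | O=Cc1c(OCC[Si](C)(C)C)cccc1I | intermediate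
15 | methyl (2E)-3-{2-iodo-6-[2-(trimethylsilyl)ethoxy]phenyl}prop-2-enoate | COC(=O)/C=C/c1c(OCC[Si](C)(C)C)cccc1I | intermediate
16 | methyl 3-{2-iodo-6-[2-(trimethylsilyl)ethoxy]phenyl}propanoate | COC(=O)CCc1c(OCC[Si](C)(C)C)cccc1I | intermediate
17 | methyl 3-[(3R)-3-{5-(2-methylbut-3-en-2-yl)-2,4-bis[2-(trimethylsilyl)ethoxy]phenyl}-7-[2-(trimethylsilyl)ethoxy]-3,4-dihydro-2H-chromen-8-yl]propanoate | C=CC(C)(C)c1cc([C@@H]2COc3c(ccc(OCC[Si](C)(C)C)c3CCC(=O)OC)C2)c(OCC[Si](C)(C)C)cc1OCC[Si](C)(C)C | intermediate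
18 | 4-[(3R)-3-{5-(2-methylbut-3-en-2-yl)-2,4-bis[2-(trimethylsilyl)ethoxy]phenyl}-7-[2-(trimethylsilyl)ethoxy]-3,4-dihydro-2H-chromen-8-yl]butan-2-one | C=CC(C)(C)c1cc([C@@H]2COc3c(ccc(OCC[Si](C)(C)C)c3CCC(C)=O)C2)c(OCC[Si](C)(C)C)cc1OCC[Si](C)(C)C | intermediate
19 | 4-[(3R)-3-{5-(2-methylbut-3-en-2-yl)-2,4-bis[2-(trimethylsilyl)ethoxy]phenyl}-7-[2-(trimethylsilyl)ethoxy]-3,4-dihydro-2H-chromen-8-yl]-2-methylbutan-2-ol | C=CC(C)(C)c1cc([C@@H]2COc3c(ccc(OCC[Si](C)(C)C)c3CCC(C)(C)O)C2)c(OCC[Si](C)(C)C)cc1OCC[Si](C)(C)C | intermediate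
20 | 4-[(3R)-7-hydroxy-8-(3-hydroxy-3-methylbutyl)-3,4-dihydro-2H-chromen-3-yl]-6-(2-methylbut-3-en-2-yl)benzene-1,3-diol | C=CC(C)(C)c1cc([C@@H]2COc3c(ccc(O)c3CCC(C)(C)O)C2)c(O)cc1O | target

**Step count and risks**

Total step count: 13. Longest linear sequence: 10 steps (steps 1 to 7, then 11 to 13).

Step 11 (proposed method). Under the carbonate base the bromohydrin may close back to the oxetane or lose HBr faster than its β-branched C–Br bond adds to the palladacycle. The palladium alkoxide may also undergo β-hydride elimination instead of C–O reductive elimination. The fallback sets out from 12 and returns at 17, making the two bonds in two separate, known operations. Compound 12 is silylated (TBSCl, imidazole, DMF) to the tert-butyldimethylsilyl ether F1 and converted with Zn dust and LiCl in THF into the alkylzinc bromide F2. In parallel, commercial 2-bromo-6-fluorobenzaldehyde is taken through the reactions of steps 8 to 10, giving 2-bromo-6-[2-(trimethylsilyl)ethoxy]benzaldehyde F3, then methyl (2E)-3-{2-bromo-6-[2-(trimethylsilyl)ethoxy]phenyl}prop-2-enoate F4, then methyl 3-{2-bromo-6-[2-(trimethylsilyl)ethoxy]phenyl}propanoate F5. NIS iodinates this para to the ether oxygen to give methyl 3-{2-bromo-3-iodo-6-[2-(trimethylsilyl)ethoxy]phenyl}propanoate F6. Negishi coupling of the zinc reagent with this arene at the C–I bond (Pd(OAc)2, SPhos, THF, rt) should give the aryl bromide F7. The silyl ether is cleaved with camphorsulfonic acid in MeOH to the alcohol F8. Intramolecular aryl etherification at the C–Br bond (Pd(OAc)2, 2-di-tert-butylphosphino-1,1'-binaphthyl, Cs2CO3, toluene, 80 °C) then closes ring C and gives 17.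

Step 7. The crowded ortho-alkoxy aryl group may erode the discrimination between the two enantiotopic CH2 groups, or the sense of induction may be opposite to that assumed. The fallback sets out from 8 and returns at 12; it replaces the catalytic oxetane opening by enzymatic desymmetrisation of a diol and also bypasses step 6. Arylation of diethyl malonate with 8 (CuI, 2-picolinic acid, Cs2CO3, dioxane, 70 °C) gives the arylmalonate F9. LiAlH4 in THF reduces it to the prochiral diol F10. Lipase-catalysed monoacetylation (Burkholderia cepacia lipase, vinyl acetate, t-BuOMe, enzyme chosen for the S product) gives the monoacetate F11. Appel bromination (CBr4, PPh3, CH2Cl2) gives the bromo acetate F12, and acid-catalysed methanolysis (AcCl cat., MeOH) gives 12.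

Step 3. The rearrangement may lose regiocontrol through migration to the carbon between the two oxygens, and the product may rearrange further or cyclise at the temperature needed. The fallback sets out from 1 and returns at 7; it builds the quaternary benzylic carbon by cross-coupling instead of by a sigmatropic shift. Double Mitsunobu etherification of 1 (Me3SiCH2CH2OH, PPh3, DIAD) gives the bis-ether F13. NBS in MeCN brominates it para to one ether oxygen to give the aryl bromide F14. α-Arylation of isobutyraldehyde (Pd(OAc)2, rac-BINAP, Cs2CO3, dioxane, 80 °C) gives the quaternary aldehyde F15, and Wittig methylenation (Ph3PCH3Br, KOt-Bu, THF) gives 7.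

Further compounds

F1 | step 11 | tert-butyl{[(2R)-3-bromo-2-{5-(2-methylbut-3-en-2-yl)-2,4-bis[2-(trimethylsilyl)ethoxy]phenyl}propyl]oxy}dimethylsilane | C=CC(C)(C)c1cc([C@@H](CBr)CO[Si](C)(C)C(C)(C)C)c(OCC[Si](C)(C)C)cc1OCC[Si](C)(C)C
F2 | step 11 | bromo[(2R)-3-{[tert-butyl(dimethyl)silyl]oxy}-2-{5-(2-methylbut-3-en-2-yl)-2,4-bis[2-(trimethylsilyl)ethoxy]phenyl}propyl]zinc | C=CC(C)(C)c1cc([C@@H](C[Zn]Br)CO[Si](C)(C)C(C)(C)C)c(OCC[Si](C)(C)C)cc1OCC[Si](C)(C)C
F3 | step 11 | 2-bromo-6-[2-(trimethylsilyl)ethoxy]benzaldehyde | O=Cc1c(OCC[Si](C)(C)C)cccc1Br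
F4 | step 11 | methyl (2E)-3-{2-bromo-6-[2-(trimethylsilyl)ethoxy]phenyl}prop-2-enoate | COC(=O)/C=C/c1c(OCC[Si](C)(C)C)cccc1Br
F5 | step 11 | methyl 3-{2-bromo-6-[2-(trimethylsilyl)ethoxy]phenyl}propanoate | COC(=O)CCc1c(OCC[Si](C)(C)C)cccc1Br
F6 | step 11 | methyl 3-{2-bromo-3-iodo-6-[2-(trimethylsilyl)ethoxy]phenyl}propanoate | COC(=O)CCc1c(OCC[Si](C)(C)C)ccc(I)c1Br
F7 | step 11 | methyl 3-{2-bromo-3-[(2R)-3-{[tert-butyl(dimethyl)silyl]oxy}-2-{5-(2-methylbut-3-en-2-yl)-2,4-bis[2-(trimethylsilyl)ethoxy]phenyl}propyl]-6-[2-(trimethylsilyl)ethoxy]phenyl}propanoate | C=CC(C)(C)c1cc([C@@H](Cc2ccc(OCC[Si](C)(C)C)c(CCC(=O)OC)c2Br)CO[Si](C)(C)C(C)(C)C)c(OCC[Si](C)(C)C)cc1OCC[Si](C)(C)C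
F8 | step 11 | methyl 3-{2-bromo-3-[(2R)-3-hydroxy-2-{5-(2-methylbut-3-en-2-yl)-2,4-bis[2-(trimethylsilyl)ethoxy]phenyl}propyl]-6-[2-(trimethylsilyl)ethoxy]phenyl}propanoate | C=CC(C)(C)c1cc([C@@H](Cc2ccc(OCC[Si](C)(C)C)c(CCC(=O)OC)c2Br)CO)c(OCC[Si](C)(C)C)cc1OCC[Si](C)(C)C
F9 | step 7 | diethyl 2-{5-(2-methylbut-3-en-2-yl)-2,4-bis[2-(trimethylsilyl)ethoxy]phenyl}propanedioate | CCOC(=O)C(C(=O)OCC)c1cc(C(C)(C)C=C)c(OCC[Si](C)(C)C)cc1OCC[Si](C)(C)C
F10 | step 7 | 2-{5-(2-methylbut-3-en-2-yl)-2,4-bis[2-(trimethylsilyl)ethoxy]phenyl}propane-1,3-diol | OCC(CO)c1cc(C(C)(C)C=C)c(OCC[Si](C)(C)C)cc1OCC[Si](C)(C)C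
F11 | step 7 | (2S)-3-hydroxy-2-{5-(2-methylbut-3-en-2-yl)-2,4-bis[2-(trimethylsilyl)ethoxy]phenyl}propyl acetate | C=CC(C)(C)c1cc([C@@H](CO)COC(C)=O)c(OCC[Si](C)(C)C)cc1OCC[Si](C)(C)C
F12 | step 7 | (2R)-3-bromo-2-{5-(2-methylbut-3-en-2-yl)-2,4-bis[2-(trimethylsilyl)ethoxy]phenyl}propyl acetate | C=CC(C)(C)c1cc([C@@H](CBr)COC(C)=O)c(OCC[Si](C)(C)C)cc1OCC[Si](C)(C)C
F13 | step 3 | 1,3-bis[2-(trimethylsilyl)ethoxy]benzene | C[Si](C)(C)CCOc1cccc(OCC[Si](C)(C)C)c1
F14 | step 3 | 1-bromo-2,4-bis[2-(trimethylsilyl)ethoxy]benzene | Brc1ccc(OCC[Si](C)(C)C)cc1OCC[Si](C)(C)C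
F15 | step 3 | 2-{2,4-bis[2-(trimethylsilyl)ethoxy]phenyl}-2-methylpropanal | O=CC(C)(C)c1ccc(OCC[Si](C)(C)C)cc1OCC[Si](C)(C)C
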